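## Retrosynthetic overview

1. The target is reached by epoxidising the C13=C14 alkene of an eight-membered cyclic ether (ring C, O–C8–C9–C11–C12–C13–C14–C15). Ring C is closed last, by ring-closing metathesis between a C8 O-allyl group and a C13 isopropenyl group.
2. The equatorial C3 bromide comes from hydrogen-atom-transfer hydrogenation of a C2=C3 alkenyl bromide made from a C3 ketone. The C11–C13 chain is grown from a C9 ester by olefination.
3. Rings A and B are formed together by an intramolecular Diels–Alder reaction of an acyclic trienoate (bonds C5–C10 and C8–C9). The strategy rests on the trans-fused decalin C1–C10: its four contiguous stereocentres C5, C10, C9 and C8 (axial methyls on C8 and C10, equatorial oxygen on C8, equatorial carbon on C9) map onto one endo transition state of an (E)-enoate and a (Z)-1-silyloxy-1-methyl diene.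
4. The trienoate is assembled from methyl geranate (C9–C11, C1–C3, C20), a prenyl unit added enantioselectively at C3 (C4, C5, C18, C19) and a four-carbon ketal sulfone (C6–C8, C17) joined by Julia–Kocienski olefination.
5. Ring order: A and B at once, then C, then the epoxide.

Key step: step 10

Assumptions and conventions:
- Labdane numbering is used for all bicyclic compounds (decalin C1–C10, C11 on C9, methyls C17 on C8, C18/C19 on C4, C20 on C10).
- "Ring configuration Q" means a trans-fused decalin with the C10 methyl, the C8 methyl, the C9 carbon substituent and an equatorial C3 substituent on one face, and H-5, H-9 and the C8 oxygen on the other face. The absolute sense is that of the SMILES (C10 is R in every bicyclic compound).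
- The prenylborane derived from (+)-α-pinene is taken to attack the Si face of aldehyde 3, as it does with simple aliphatic aldehydes. The antipodal borane would be used if the sense proved opposite.
- TBS = tert-butyldimethylsilyl.

## Route

Step 1
Reactants: 1 methyl geranate
Product: 3 methyl (2E)-3-methyl-6-oxohex-2-enoate, via ozonide 2 (not isolated)
Conditions: O3, CH2Cl2, −78 °C (indicator end-point); then Me2S, −78 °C → rt
Reagents that add atoms: ozone, [O-][O+]=O
Why: Ozonolysis with reductive work-up, in which the electron-rich trisubstituted C6=C7 alkene reacts far faster with ozone than the conjugated electron-poor enoate alkene, so stopping at the end-point should cleave only the isopropylidene end and keep the (E)-enoate that later serves as dienophile.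

Step 2
Reactants: 3 methyl (2E)-3-methyl-6-oxohex-2-enoate
Product: 5 methyl (2E,6R)-6-hydroxy-3,7,7-trimethylnona-2,8-dienoate, via borinate ester 4 (not isolated)
Conditions: (−)-Ipc2BH [from (+)-α-pinene], 3-methylbuta-1,2-diene, THF, −25 °C; then 3, −78 °C; NaBO3·4H2O, H2O, rt
Reagents that add atoms: 3-methylbuta-1,2-diene, CC(C)=C=C (carried as the prenyl group of the borane)
Why: Asymmetric allylboration with allylic transposition through a chair six-membered transition state, in which the primary prenylborane reacts at its dimethyl-substituted γ-carbon to build the C4 quaternary carbon and a vinyl handle for C5 in one bond-forming event, while the isopinocampheyl groups direct attack to the Si face of the aldehyde and set C3 as R.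

Step 3
Reactants: 5 methyl (2E,6R)-6-hydroxy-3,7,7-trimethylnona-2,8-dienoate
Product: 6 methyl (2E,6R)-6-(benzyloxy)-3,7,7-trimethylnona-2,8-dienoate
Conditions: BnOC(=NH)CCl3, TfOH (cat.), CH2Cl2/cyclohexane, 0 °C → rt
Reagents that add atoms: benzyl 2,2,2-trichloroacetimidate, ClC(Cl)(Cl)C(=N)OCc1ccccc1
Why: Acid-catalysed O-benzylation with a trichloroacetimidate avoids alkoxide conditions under which the C3 alkoxide could add to the enoate, and gives an ether that survives base, heat and silyl triflate and is later removed by hydrogenolysis.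

Step 4
Reactants: 6 methyl (2E,6R)-6-(benzyloxy)-3,7,7-trimethylnona-2,8-dienoate
Product: 8 methyl (2E,6R)-6-(benzyloxy)-3,7,7-trimethyl-8-oxooct-2-enoate, via vicinal diol 7 (not isolated)
Conditions: OsO4 (cat.), NaIO4, 2,6-lutidine, 1,4-dioxane/H2O, rt
Reagents that add atoms: sodium periodate, [Na+].[O-]I(=O)(=O)=O (terminal oxygen source, delivered through catalytic OsO4, O=[Os](=O)(=O)=O)
Why: Lemieux–Johnson cleavage, in which osmium tetroxide dihydroxylates the monosubstituted terminal alkene in preference to the trisubstituted conjugated enoate and periodate cleaves the diol to the non-enolisable C5 aldehyde.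

Step 5
Reactants: 9 2-(2-bromoethyl)-2-methyl-1,3-dioxolane
Product: 10 5-{[2-(2-methyl-1,3-dioxolan-2-yl)ethyl]sulfanyl}-1-phenyl-1H-tetrazole
Conditions: 1-phenyl-1H-tetrazole-5-thiol, K2CO3, DMF, rt
Reagents that add atoms: 1-phenyl-1H-tetrazole-5-thiol, Sc1nnnn1-c1ccccc1
Why: SN2 thioetherification of an unhindered primary bromide by the soft tetrazolethiolate, to which the ketal is inert.

Step 6
Reactants: 10 5-{[2-(2-methyl-1,3-dioxolan-2-yl)ethyl]sulfanyl}-1-phenyl-1H-tetrazole
Product: 11 5-{[2-(2-methyl-1,3-dioxolan-2-yl)ethyl]sulfonyl}-1-phenyl-1H-tetrazole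
Conditions: H2O2 (30 % aq.), (NH4)6Mo7O24·4H2O (cat.), EtOH, 0 °C → rt
Reagents that add atoms: hydrogen peroxide, OO
Why: Molybdate-catalysed peroxide oxidation of the sulfide to the sulfone under conditions mild enough for the dioxolane.

Step 7
Reactants: 8 methyl (2E,6R)-6-(benzyloxy)-3,7,7-trimethyl-8-oxooct-2-enoate; 11 5-{[2-(2-methyl-1,3-dioxolan-2-yl)ethyl]sulfonyl}-1-phenyl-1H-tetrazole
Product: 14 methyl (2E,6R,8E)-6-(benzyloxy)-3,7,7-trimethyl-10-(2-methyl-1,3-dioxolan-2-yl)deca-2,8-dienoate, via potassium sulfonyl carbanion 12 (not isolated), via β-alkoxy sulfone adduct 13 (not isolated)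
Conditions: 11, KHMDS, DME, −60 °C; then 8, −60 °C → rt
Reagents that add atoms: none
Why: Julia–Kocienski olefination, in which the metalated phenyltetrazolyl sulfone adds to the α-quaternary non-enolisable aldehyde and Smiles rearrangement with loss of sulfur dioxide and tetrazolate gives the C5=C6 alkene, with (E)-selectivity expected from the anti adduct favoured by a bulky aldehyde and a potassium counter-ion in DME.

Step 8
Reactants: 14 methyl (2E,6R,8E)-6-(benzyloxy)-3,7,7-trimethyl-10-(2-methyl-1,3-dioxolan-2-yl)deca-2,8-dienoate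
Product: 15 methyl (2E,6R,8E)-6-(benzyloxy)-3,7,7-trimethyl-11-oxododeca-2,8-dienoate
Conditions: PPTS (cat.), acetone/H2O, 40 °C
Reagents that add atoms: water, O
Why: Mild acid-catalysed ketal hydrolysis releases the methyl ketone, and pyridinium tosylate is weak enough that the β,γ-alkene should not move into conjugation while the benzyl ether and enoate are untouched.

Step 9
Reactants: 15 methyl (2E,6R,8E)-6-(benzyloxy)-3,7,7-trimethyl-11-oxododeca-2,8-dienoate
Product: 16 methyl (2E,6R,8E,10Z)-6-(benzyloxy)-11-[(tert-butyldimethylsilyl)oxy]-3,7,7-trimethyldodeca-2,8,10-trienoate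
Conditions: TBSOTf, Et3N, CH2Cl2, −78 → 0 °C
Reagents that add atoms: tert-butyldimethylsilyl trifluoromethanesulfonate, CC(C)(C)[Si](C)(C)OS(=O)(=O)C(F)(F)F
Why: Soft enolisation with silyl triflate and amine removes the doubly activated C7 proton and not a methyl proton, and the conjugated dienol ether should form with the silyloxy group cis to the vinyl group (Z), the isomer that avoids allylic strain between the C8 methyl and H-6.

Step 10
Reactants: 16 methyl (2E,6R,8E,10Z)-6-(benzyloxy)-11-[(tert-butyldimethylsilyl)oxy]-3,7,7-trimethyldodeca-2,8,10-trienoate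
Product: 17 methyl (3R)-3-benzyloxy-8-(tert-butyldimethylsilyloxy)-4,4,8,10-tetramethyl-trans-decal-6-ene-9-carboxylate (labdane numbering; ring configuration Q)
Conditions: toluene (0.01 M), BHT, Et3N (cat.), sealed tube, 180 °C
Reagents that add atoms: none
Why: Thermal intramolecular Diels–Alder reaction, a concerted but asynchronous suprafacial [4+2] between the electron-rich (Z)-silyloxydiene C5=C6–C7=C8 and the enoate C9=C10, in which the C5–C10 bond (diene terminus remote from oxygen to the enoate β-carbon) is the more advanced and C8–C9 follows. The closest known reaction type is the thermal cyclisation of deca-1,7,9-trienes carrying a terminal ester to trans-fused octalins, including cases with oxygenated dienes. Ring A closes through the four-carbon tether C1–C4 in a chair-like array (bond C5–C10), helped by the gem-dimethyl group at C4, and ring B is the new cyclohexene made by the cycloaddition itself (bonds C5–C10 and C8–C9, with C6=C7 left behind). C10 and C9 are set cis (methyl and ester) by the (E)-geometry of the enoate, the trans fusion C5/C10 by the transition state that keeps the tether anti to the diene and the ester endo, C8 by the (Z)-geometry of the enol ether, whose inside silyloxy group ends on the face of H-5 and H-9, and the absolute sense of all four by the C3 benzyloxy group, which prefers the equatorial site of the chair-like tether. The step needs endo over exo selectivity and one diene face; the first should be secured by the ester under the diene with the smaller C10 methyl axial, the second only by the equatorial preference at C3, so some C3-axial diastereomer is expected and is to be removed by chromatography before C3 is oxidised.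

Step 11
Reactants: 17 methyl (3R)-3-benzyloxy-8-(tert-butyldimethylsilyloxy)-4,4,8,10-tetramethyl-trans-decal-6-ene-9-carboxylate
Product: 18 methyl (3R)-3-hydroxy-8-(tert-butyldimethylsilyloxy)-4,4,8,10-tetramethyl-trans-decalin-9-carboxylate (ring configuration Q)
Conditions: H2 (4 atm), Pd/C, EtOAc, rt
Reagents that add atoms: none
Why: Heterogeneous hydrogenation saturates the cis ring alkene C6=C7 and hydrogenolyses the benzyl ether in one operation, while the tertiary silyl ether and the ester are inert and no stereocentre is created.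

Step 12
Reactants: 18 methyl (3R)-3-hydroxy-8-(tert-butyldimethylsilyloxy)-4,4,8,10-tetramethyl-trans-decalin-9-carboxylate
Product: 19 methyl 8-(tert-butyldimethylsilyloxy)-4,4,8,10-tetramethyl-3-oxo-trans-decalin-9-carboxylate (ring configuration Q)
Conditions: Dess–Martin periodinane, CH2Cl2, rt
Reagents that add atoms: none
Why: Dess–Martin oxidation of the hindered secondary C3 alcohol to the ketone under neutral conditions that leave the β-silyloxy ester alone.

Step 13
Reactants: 19 methyl 8-(tert-butyldimethylsilyloxy)-4,4,8,10-tetramethyl-3-oxo-trans-decalin-9-carboxylate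
Product: 21 methyl 8-(tert-butyldimethylsilyloxy)-4,4,8,10-tetramethyl-3-(trifluoromethanesulfonyloxy)-trans-decal-2-ene-9-carboxylate (ring configuration Q), via potassium enolate 20 (not isolated)
Conditions: KHMDS, THF, −78 °C; then PhNTf2, −78 → 0 °C
Reagents that add atoms: N-phenylbis(trifluoromethanesulfonimide), FC(F)(F)S(=O)(=O)N(c1ccccc1)S(=O)(=O)C(F)(F)F
Why: Enolisation can only occur toward C2 because C4 is quaternary, and O-triflation of the enolate gives the C2=C3 enol triflate, the hindered C9 ester proton not being removed by one equivalent of base at −78 °C.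

Step 14
Reactants: 21 methyl 8-(tert-butyldimethylsilyloxy)-4,4,8,10-tetramethyl-3-(trifluoromethanesulfonyloxy)-trans-decal-2-ene-9-carboxylate
Product: 22 methyl 3-bromo-8-(tert-butyldimethylsilyloxy)-4,4,8,10-tetramethyl-trans-decal-2-ene-9-carboxylate (ring configuration Q)
Conditions: Ni(OAc)2·4H2O (cat.), 1,5-cyclooctadiene (cat.), Zn (cat.), LiBr, DMA/THF, rt
Reagents that add atoms: lithium bromide, [Li+].[Br-]
Why: Nickel-catalysed halide exchange of an enol triflate (oxidative addition to zerovalent nickel, triflate-for-bromide exchange and C–Br reductive elimination) converts the triflate into the alkenyl bromide with the double bond in place.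

Step 15
Reactants: 22 methyl 3-bromo-8-(tert-butyldimethylsilyloxy)-4,4,8,10-tetramethyl-trans-decal-2-ene-9-carboxylate
Product: 23 methyl (3R)-3-bromo-8-(tert-butyldimethylsilyloxy)-4,4,8,10-tetramethyl-trans-decalin-9-carboxylate (ring configuration Q)
Conditions: Mn(dpm)3 (cat.; dpm = 2,2,6,6-tetramethylheptane-3,5-dionate), PhSiH3, t-BuOOH, i-PrOH, rt
Reagents that add atoms: none
Why: Metal-hydride hydrogen-atom-transfer hydrogenation of an alkenyl halide, in which hydrogen-atom transfer to C2 gives the α-bromo C3 radical that takes its second hydrogen axially from the face away from the axial C4 and C10 methyls, so that bromine ends equatorial (3R, also the thermodynamically preferred epimer) without the hydrodebromination that a palladium catalyst would cause.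

Step 16
Reactants: 23 methyl (3R)-3-bromo-8-(tert-butyldimethylsilyloxy)-4,4,8,10-tetramethyl-trans-decalin-9-carboxylate
Product: 24 [(3R)-3-bromo-8-(tert-butyldimethylsilyloxy)-4,4,8,10-tetramethyl-trans-decalin-9-yl]methanol (ring configuration Q)
Conditions: DIBAL-H, CH2Cl2, −78 °C → rt; Rochelle salt work-up
Reagents that add atoms: none
Why: Hydride reduction of the hindered ester to the primary alcohol with an electrophilic aluminium hydride that does not attack the neopentylic secondary bromide.

Step 17
Reactants: 24 [(3R)-3-bromo-8-(tert-butyldimethylsilyloxy)-4,4,8,10-tetramethyl-trans-decalin-9-yl]methanol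
Product: 25 (3R)-3-bromo-8-(tert-butyldimethylsilyloxy)-4,4,8,10-tetramethyl-trans-decalin-9-carbaldehyde (ring configuration Q)
Conditions: Dess–Martin periodinane, pyridine, CH2Cl2, 0 °C → rt
Reagents that add atoms: none
Why: Dess–Martin oxidation gives the C11 aldehyde without epimerising C9, whose equatorial substituent is already the stable one, and without β-elimination of the silyloxy group.

Step 18
Reactants: 25 (3R)-3-bromo-8-(tert-butyldimethylsilyloxy)-4,4,8,10-tetramethyl-trans-decalin-9-carbaldehyde
Product: 26 (3E)-4-[(3R)-3-bromo-8-(tert-butyldimethylsilyloxy)-4,4,8,10-tetramethyl-trans-decalin-9-yl]but-3-en-2-one (ring configuration Q)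
Conditions: (MeO)2P(O)CH2C(O)CH3, NaH, THF, 0 °C → rt
Reagents that add atoms: dimethyl (2-oxopropyl)phosphonate, COP(=O)(CC(C)=O)OC
Why: Horner–Wadsworth–Emmons olefination of the aldehyde with the stabilised ketophosphonate anion, which is weakly basic and small enough to reach the hindered carbonyl, gives the (E)-enone that carries C12, C13 and C16.

Step 19
Reactants: 26 (3E)-4-[(3R)-3-bromo-8-(tert-butyldimethylsilyloxy)-4,4,8,10-tetramethyl-trans-decalin-9-yl]but-3-en-2-one
Product: 27 4-[(3R)-3-bromo-8-(tert-butyldimethylsilyloxy)-4,4,8,10-tetramethyl-trans-decalin-9-yl]butan-2-one (ring configuration Q)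
Conditions: H2 (1 atm), RhCl(PPh3)3 (cat.), toluene, rt
Reagents that add atoms: none
Why: Homogeneous hydrogenation with RhCl(PPh3)3 reduces the disubstituted enone alkene and neither hydrogenolyses the alkyl bromide nor reduces the ketone.

Step 20
Reactants: 27 4-[(3R)-3-bromo-8-(tert-butyldimethylsilyloxy)-4,4,8,10-tetramethyl-trans-decalin-9-yl]butan-2-one
Product: 28 tert-butyldimethylsilyl ether of (3R)-3-bromo-4,4,8,10-tetramethyl-9-(3-methylbut-3-en-1-yl)-trans-decalin-8-ol (ring configuration Q)
Conditions: Ph3PCH3Br, KOt-Bu, THF, 0 °C → rt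
Reagents that add atoms: methyltriphenylphosphonium bromide, C[P+](c1ccccc1)(c1ccccc1)c1ccccc1.[Br-]
Why: Wittig methylenation of the methyl ketone installs the 1,1-disubstituted alkene, and the non-stabilised ylide should neither displace nor eliminate the hindered equatorial bromide.

Step 21
Reactants: 28 tert-butyldimethylsilyl ether of (3R)-3-bromo-4,4,8,10-tetramethyl-9-(3-methylbut-3-en-1-yl)-trans-decalin-8-ol
Product: 29 (3R)-3-bromo-4,4,8,10-tetramethyl-9-(3-methylbut-3-en-1-yl)-trans-decalin-8-ol (ring configuration Q)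
Conditions: TBAF, THF, 60 °C
Reagents that add atoms: none
Why: Fluoride-mediated cleavage of the tertiary silyl ether under non-acidic conditions, chosen because acid would add the C8 hydroxyl across the isopropenyl group to give a six-membered ether.

Step 22
Reactants: 29 (3R)-3-bromo-4,4,8,10-tetramethyl-9-(3-methylbut-3-en-1-yl)-trans-decalin-8-ol
Product: 31 (3R)-8-allyloxy-3-bromo-4,4,8,10-tetramethyl-9-(3-methylbut-3-en-1-yl)-trans-decalin (ring configuration Q), via potassium alkoxide 30 (not isolated)
Conditions: KH, THF, 0 °C; then allyl bromide, 18-crown-6 (cat.), 0 °C → rt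
Reagents that add atoms: allyl bromide, C=CCBr
Why: Williamson etherification in which the potassium tertiary alkoxide is alkylated by the reactive allylic bromide, while the equatorial C3 bromide has no antiperiplanar hydrogen and should resist elimination.

Step 23
Reactants: 31 (3R)-8-allyloxy-3-bromo-4,4,8,10-tetramethyl-9-(3-methylbut-3-en-1-yl)-trans-decalin
Product: 32 (3R,13Z)-3-bromo-8,15-epoxylabd-13-ene (ring configuration Q)
Conditions: second-generation Hoveyda–Grubbs catalyst (cat.), 1,4-benzoquinone (cat.), toluene (1 mM), 80 °C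
Reagents that add atoms: none
Why: Ring-closing metathesis in which the ruthenium carbene loads on the allyl ether and closes onto the 1,1-disubstituted alkene with loss of ethene, the trans-diequatorial C8–O and C9–C11 bonds holding the two arms gauche, and the eight-membered ring can only contain the (Z)-alkene.

Step 24
Reactants: 32 (3R,13Z)-3-bromo-8,15-epoxylabd-13-ene
Product: 33 (3R,5S,8S,9S,10R,13S,14R)-3-bromo-8,15:13,14-diepoxylabdane (CNP0311742.1)
Conditions: dimethyldioxirane, acetone, −20 → 0 °C
Reagents that add atoms: dimethyldioxirane, CC1(C)OO1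
Why: Epoxidation by a dioxirane under neutral conditions, in which the C12–C15 bridge of the expected ring conformer lies on the face away from the axial C8 and C10 methyls and the oxidant attacks the outer face of the alkene, which should set C13 as S and C14 as R.

## Compound list

1 | methyl geranate, methyl (2E)-3,7-dimethylocta-2,6-dienoate | COC(=O)/C=C(\C)CCC=C(C)C | starting material
2 | methyl (2E)-5-(5,5-dimethyl-1,2,4-trioxolan-3-yl)-3-methylpent-2-enoate (ozonide, not isolated) | COC(=O)/C=C(\C)CCC1OOC(C)(C)O1 | intermediate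
3 | methyl (2E)-3-methyl-6-oxohex-2-enoate | COC(=O)/C=C(\C)CCC=O | intermediate
4 | diisopinocampheylborinate ester of 5 (not isolated) | COC(=O)/C=C(\C)CC[C@@H](OB([C@@H]1C[C@@H]2C[C@H]([C@H]1C)C2(C)C)[C@@H]1C[C@@H]2C[C@H]([C@H]1C)C2(C)C)C(C)(C)C=C | intermediate
5 | methyl (2E,6R)-6-hydroxy-3,7,7-trimethylnona-2,8-dienoate | COC(=O)/C=C(\C)CC[C@@H](O)C(C)(C)C=C | intermediate
6 | methyl (2E,6R)-6-(benzyloxy)-3,7,7-trimethylnona-2,8-dienoate | COC(=O)/C=C(\C)CC[C@@H](OCc1ccccc1)C(C)(C)C=C | intermediate
7 | methyl (2E,6R)-6-(benzyloxy)-8,9-dihydroxy-3,7,7-trimethylnon-2-enoate, both C8 epimers (not isolated) | COC(=O)/C=C(\C)CC[C@@H](OCc1ccccc1)C(C)(C)C(O)CO | intermediate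
8 | methyl (2E,6R)-6-(benzyloxy)-3,7,7-trimethyl-8-oxooct-2-enoate | COC(=O)/C=C(\C)CC[C@@H](OCc1ccccc1)C(C)(C)C=O | intermediate
9 | 2-(2-bromoethyl)-2-methyl-1,3-dioxolane | CC1(CCBr)OCCO1 | starting material
10 | 5-{[2-(2-methyl-1,3-dioxolan-2-yl)ethyl]sulfanyl}-1-phenyl-1H-tetrazole | CC1(CCSc2nnnn2-c2ccccc2)OCCO1 | intermediate
11 | 5-{[2-(2-methyl-1,3-dioxolan-2-yl)ethyl]sulfonyl}-1-phenyl-1H-tetrazole | CC1(CCS(=O)(=O)c2nnnn2-c2ccccc2)OCCO1 | intermediate
12 | potassium α-sulfonyl carbanion of 11 (not isolated) | CC1(C[CH-]S(=O)(=O)c2nnnn2-c2ccccc2)OCCO1.[K+] | intermediate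
13 | potassium β-alkoxy sulfone adduct of 8 and 12, mixture of diastereomers (not isolated) | COC(=O)/C=C(\C)CC[C@@H](OCc1ccccc1)C(C)(C)C([O-])C(CC1(C)OCCO1)S(=O)(=O)c1nnnn1-c1ccccc1.[K+] | intermediate
14 | methyl (2E,6R,8E)-6-(benzyloxy)-3,7,7-trimethyl-10-(2-methyl-1,3-dioxolan-2-yl)deca-2,8-dienoate | COC(=O)/C=C(\C)CC[C@@H](OCc1ccccc1)C(C)(C)/C=C/CC1(C)OCCO1 | intermediate
15 | methyl (2E,6R,8E)-6-(benzyloxy)-3,7,7-trimethyl-11-oxododeca-2,8-dienoate | COC(=O)/C=C(\C)CC[C@@H](OCc1ccccc1)C(C)(C)/C=C/CC(C)=O | intermediate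
16 | methyl (2E,6R,8E,10Z)-6-(benzyloxy)-11-[(tert-butyldimethylsilyl)oxy]-3,7,7-trimethyldodeca-2,8,10-trienoate (Diels–Alder precursor) | COC(=O)/C=C(\C)CC[C@@H](OCc1ccccc1)C(C)(C)/C=C/C=C(/C)O[Si](C)(C)C(C)(C)C | intermediate
17 | methyl (3R)-3-benzyloxy-8-(TBS-oxy)-4,4,8,10-tetramethyl-trans-decal-6-ene-9-carboxylate; 3-OBn equatorial; 10-Me, 8-Me, 9-CO2Me on one face; H-5, H-9, 8-OTBS on the other | CC1(C)[C@H](OCc2ccccc2)CC[C@]2(C)[C@@H]1C=C[C@](C)(O[Si](C)(C)C(C)(C)C)[C@H]2C(=O)OC | intermediate
18 | methyl (3R)-3-hydroxy-8-(TBS-oxy)-4,4,8,10-tetramethyl-trans-decalin-9-carboxylate, ring configuration Q | CC1(C)[C@H](O)CC[C@]2(C)[C@@H]1CC[C@](C)(O[Si](C)(C)C(C)(C)C)[C@H]2C(=O)OC | intermediate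
19 | methyl 8-(TBS-oxy)-4,4,8,10-tetramethyl-3-oxo-trans-decalin-9-carboxylate, ring configuration Q | CC1(C)C(=O)CC[C@]2(C)[C@@H]1CC[C@](C)(O[Si](C)(C)C(C)(C)C)[C@H]2C(=O)OC | intermediate
20 | potassium C2=C3 enolate of 19 (not isolated) | CC1(C)C([O-])=CC[C@]2(C)[C@@H]1CC[C@](C)(O[Si](C)(C)C(C)(C)C)[C@H]2C(=O)OC.[K+] | intermediate
21 | methyl 8-(TBS-oxy)-4,4,8,10-tetramethyl-3-(trifluoromethanesulfonyloxy)-trans-decal-2-ene-9-carboxylate, ring configuration Q | CC1(C)C(OS(=O)(=O)C(F)(F)F)=CC[C@]2(C)[C@@H]1CC[C@](C)(O[Si](C)(C)C(C)(C)C)[C@H]2C(=O)OC | intermediate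
22 | methyl 3-bromo-8-(TBS-oxy)-4,4,8,10-tetramethyl-trans-decal-2-ene-9-carboxylate, ring configuration Q | CC1(C)C(Br)=CC[C@]2(C)[C@@H]1CC[C@](C)(O[Si](C)(C)C(C)(C)C)[C@H]2C(=O)OC | intermediate
23 | methyl (3R)-3-bromo-8-(TBS-oxy)-4,4,8,10-tetramethyl-trans-decalin-9-carboxylate, Br equatorial, ring configuration Q | CC1(C)[C@H](Br)CC[C@]2(C)[C@@H]1CC[C@](C)(O[Si](C)(C)C(C)(C)C)[C@H]2C(=O)OC | intermediate
24 | [(3R)-3-bromo-8-(TBS-oxy)-4,4,8,10-tetramethyl-trans-decalin-9-yl]methanol, ring configuration Q | CC1(C)[C@H](Br)CC[C@]2(C)[C@@H]1CC[C@](C)(O[Si](C)(C)C(C)(C)C)[C@H]2CO | intermediate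
25 | (3R)-3-bromo-8-(TBS-oxy)-4,4,8,10-tetramethyl-trans-decalin-9-carbaldehyde, ring configuration Q | CC1(C)[C@H](Br)CC[C@]2(C)[C@@H]1CC[C@](C)(O[Si](C)(C)C(C)(C)C)[C@H]2C=O | intermediate
26 | (3E)-4-[(3R)-3-bromo-8-(TBS-oxy)-4,4,8,10-tetramethyl-trans-decalin-9-yl]but-3-en-2-one, ring configuration Q | CC1(C)[C@H](Br)CC[C@]2(C)[C@@H]1CC[C@](C)(O[Si](C)(C)C(C)(C)C)[C@H]2/C=C/C(C)=O | intermediate
27 | 4-[(3R)-3-bromo-8-(TBS-oxy)-4,4,8,10-tetramethyl-trans-decalin-9-yl]butan-2-one, ring configuration Q | CC1(C)[C@H](Br)CC[C@]2(C)[C@@H]1CC[C@](C)(O[Si](C)(C)C(C)(C)C)[C@H]2CCC(C)=O | intermediate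
28 | TBS ether of (3R)-3-bromo-4,4,8,10-tetramethyl-9-(3-methylbut-3-en-1-yl)-trans-decalin-8-ol, ring configuration Q | CC1(C)[C@H](Br)CC[C@]2(C)[C@@H]1CC[C@](C)(O[Si](C)(C)C(C)(C)C)[C@H]2CCC(C)=C | intermediate
29 | (3R)-3-bromo-4,4,8,10-tetramethyl-9-(3-methylbut-3-en-1-yl)-trans-decalin-8-ol, ring configuration Q | CC1(C)[C@H](Br)CC[C@]2(C)[C@@H]1CC[C@](C)(O)[C@H]2CCC(C)=C | intermediate
30 | potassium C8 alkoxide of 29 (not isolated) | CC1(C)[C@H](Br)CC[C@]2(C)[C@@H]1CC[C@](C)([O-])[C@H]2CCC(C)=C.[K+] | intermediate
31 | (3R)-8-allyloxy-3-bromo-4,4,8,10-tetramethyl-9-(3-methylbut-3-en-1-yl)-trans-decalin, ring configuration Q | CC1(C)[C@H](Br)CC[C@]2(C)[C@@H]1CC[C@](C)(OCC=C)[C@H]2CCC(C)=C | intermediate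
32 | (3R,13Z)-3-bromo-8,15-epoxylabd-13-ene, ring configuration Q | CC1(C)[C@H](Br)CC[C@]2(C)[C@@H]1CC[C@]1(C)OC/C=C(/C)CC[C@@H]21 | intermediate
33 | (3R,5S,8S,9S,10R,13S,14R)-3-bromo-8,15:13,14-diepoxylabdane, CNP0311742.1 | CC1(C)[C@H](Br)CC[C@]2(C)[C@@H]1CC[C@]1(C)OC[C@H]3O[C@@]3(C)CC[C@@H]21 | target

## Step count and risks

Total step count: 24. Longest linear sequence: 22 steps (1 to 33 through steps 1–4 and 7–24). The sulfone branch (steps 5 and 6) is two steps from 9.

Steps most likely to fail:

1. Step 10 (key cycloaddition). Both new bonds join fully substituted or neopentylic carbons and the diene carries an inside substituent, so the cycloaddition may be too slow at temperatures the silyl dienol ether tolerates. At higher temperature the endo/exo preference (trans against cis ring fusion) and the facial preference exerted by C3 may erode, and the dienol ether may lose its silyl group. The fallback sets out from 16 and comes back at 17; it keeps the same bond set but changes the activating group of the dienophile. Reduction of the ester of 16 with DIBAL-H (CH2Cl2, −78 °C) should give the allylic alcohol F1, and MnO2 the enal F2. The enal is a much stronger dienophile, so the same cycloaddition is expected at about 100 °C, through the same endo transition state, to give the octalin aldehyde F3. Pinnick oxidation (NaClO2, NaH2PO4, 2-methylbut-2-ene) to the carboxylic acid F4 and methylation with trimethylsilyldiazomethane return the material to 17.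

2. Step 23 (closure of ring C). Formation of an eight-membered ring with a trisubstituted alkene may lose to intermolecular metathesis or to isomerisation of the allyl ether to an enol ether. The fallback sets out from 25 and comes back at 32, closing ring C at C12–C13 by cross-coupling in place of metathesis at C13=C14. Wittig methylenation of 25 (Ph3PCH3Br, KOt-Bu) gives the C9 vinyl compound F5, and TBAF gives the tertiary alcohol F6. Alkylation with KH and (Z)-1-bromo-3-iodobut-2-ene gives the iodobutenyl ether F7. Hydroboration of the vinyl group with 9-BBN gives the B-alkyl borane F8. Intramolecular B-alkyl Suzuki–Miyaura coupling (PdCl2(dppf), AsPh3, Cs2CO3, DMF/THF/H2O, high dilution) forms the C12–C13 bond with retention of the alkene geometry and gives 32.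

3. Step 24 (epoxidation). The ring conformer that reacts may expose the other alkene face, so that the oxidant delivers oxygen to the wrong face and the C13,C14-diastereomer of the epoxide forms. The fallback sets out from 32 and comes back at 33, placing the oxygen by anti addition and not by direct syn delivery. NBS in aqueous acetone forms the bromonium ion on the accessible face, and water opens it at the more substituted C13 from the opposite face to give the bromohydrin F9. K2CO3 in MeOH then closes the epoxide by displacement of bromide with inversion at C14, so the oxygen ends on the face that direct epoxidation does not reach.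

Further compounds
F1 | step 10 | (2E,6R,8E,10Z)-6-(benzyloxy)-11-[(tert-butyldimethylsilyl)oxy]-3,7,7-trimethyldodeca-2,8,10-trien-1-ol | OC/C=C(\C)CC[C@@H](OCc1ccccc1)C(C)(C)/C=C/C=C(/C)O[Si](C)(C)C(C)(C)C
F2 | step 10 | (2E,6R,8E,10Z)-6-(benzyloxy)-11-[(tert-butyldimethylsilyl)oxy]-3,7,7-trimethyldodeca-2,8,10-trienal | O=C/C=C(\C)CC[C@@H](OCc1ccccc1)C(C)(C)/C=C/C=C(/C)O[Si](C)(C)C(C)(C)C
F3 | step 10 | (3R)-3-benzyloxy-8-(TBS-oxy)-4,4,8,10-tetramethyl-trans-decal-6-ene-9-carbaldehyde, ring configuration Q | CC1(C)[C@H](OCc2ccccc2)CC[C@]2(C)[C@@H]1C=C[C@](C)(O[Si](C)(C)C(C)(C)C)[C@H]2C=O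
F4 | step 10 | (3R)-3-benzyloxy-8-(TBS-oxy)-4,4,8,10-tetramethyl-trans-decal-6-ene-9-carboxylic acid, ring configuration Q | CC1(C)[C@H](OCc2ccccc2)CC[C@]2(C)[C@@H]1C=C[C@](C)(O[Si](C)(C)C(C)(C)C)[C@H]2C(=O)O
F5 | step 23 | TBS ether of (3R)-3-bromo-9-ethenyl-4,4,8,10-tetramethyl-trans-decalin-8-ol, ring configuration Q | CC1(C)[C@H](Br)CC[C@]2(C)[C@@H]1CC[C@](C)(O[Si](C)(C)C(C)(C)C)[C@H]2C=C
F6 | step 23 | (3R)-3-bromo-9-ethenyl-4,4,8,10-tetramethyl-trans-decalin-8-ol, ring configuration Q | CC1(C)[C@H](Br)CC[C@]2(C)[C@@H]1CC[C@](C)(O)[C@H]2C=C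
F7 | step 23 | (3R)-3-bromo-9-ethenyl-8-{[(2Z)-3-iodobut-2-en-1-yl]oxy}-4,4,8,10-tetramethyl-trans-decalin, ring configuration Q | CC1(C)[C@H](Br)CC[C@]2(C)[C@@H]1CC[C@](C)(OC/C=C(\I)C)[C@H]2C=C
F8 | step 23 | 9-borabicyclo[3.3.1]nonan-9-yl adduct of F7 at C12 | CC1(C)[C@H](Br)CC[C@]2(C)[C@@H]1CC[C@](C)(OC/C=C(\I)C)[C@H]2CCB1C2CCCC1CCC2
F9 | step 24 | (3R,13S,14S)-3,14-dibromo-8,15-epoxylabdan-13-ol, ring configuration Q | CC1(C)[C@H](Br)CC[C@]2(C)[C@@H]1CC[C@]1(C)OC[C@H](Br)[C@@](C)(O)CC[C@@H]21
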